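**Plan**

- Retrosynthesis first cuts the lactone C12–O bond and the ring bond C7–C8 together. In elemane numbering, C8–O, C7, C11(=C13) and C12 form the γ-hydroxy-α-methylene ester pattern that arises when a 2-(methoxycarbonyl)allyl metal adds through its γ carbon to an aldehyde, so both rings open to the acyclic C8 aldehyde / C13 bromide 22.
- Further cuts: C7–C11 (Morita–Baylis–Hillman reaction, then SN2' bromination), C6–C7 (dithiane acylation), C5–C10 (Ireland–Claisen rearrangement) and C1=C10 (Horner–Wadsworth–Emmons olefination).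
- Forward: the chain C8–C9–C10–C5–C6–C7 is built open-chain. The cyclohexane (C5–C10) and then the lactone close in one operation. The angelate, the C3 aldehyde and the epoxide follow last.
- Stereochemistry: C9 comes from (R)-glyceraldehyde. C5 and C10 come from the chair Ireland–Claisen (E ketene acetal, E alkene, face set by the dioxolane). C6 comes from a Felkin–Anh reduction, C7 and C8 from the chromium chair transition state, C1 from a C9–OH-directed epoxidation, and the angelate geometry from angelic acid.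

Key step: step 18

Remarks on the chemistry:
- Elemane numbering is used: ring C5–C10; C14 is the methyl and C1=C2 the vinyl group on C10; C4 with C3 and C15 sits on C5; C11–C13 is the methylene lactone unit.
- Compounds 1, 6, 18 and 27 are taken as purchased.
- Enoates 20–22 are drawn as the Z isomers (C6 cis to C13); any E isomer is carried along because both give the same allylchromium species.
- Compounds 2 and 19 are epimer mixtures at carbons that later become sp2.

Step 1
Reactants: 1 (R)-2,3-O-isopropylideneglyceraldehyde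
Product: 2 1-[(4R)-2,2-dimethyl-1,3-dioxolan-4-yl]ethan-1-ol (both carbinol epimers)
Conditions: MeMgBr, Et2O, −78 → 0 °C; aq. NH4Cl
Reagents that add atoms: methylmagnesium bromide, C[Mg]Br
Why: Grignard addition to the aldehyde brings in C14; the new carbinol centre is left uncontrolled because step 2 oxidises it.

Step 2
Reactants: 2 1-[(4R)-2,2-dimethyl-1,3-dioxolan-4-yl]ethan-1-ol
Product: 3 1-[(4R)-2,2-dimethyl-1,3-dioxolan-4-yl]ethan-1-one
Conditions: Dess–Martin periodinane, NaHCO3, CH2Cl2, 0 °C → rt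
Reagents that add atoms: none
Why: Dess–Martin oxidation under buffered, non-basic conditions should give the methyl ketone without enolising the α-alkoxy centre C9.

Step 3
Reactants: 3 1-[(4R)-2,2-dimethyl-1,3-dioxolan-4-yl]ethan-1-one
Product: 4 ethyl (2E)-3-[(4S)-2,2-dimethyl-1,3-dioxolan-4-yl]but-2-enoate
Conditions: (EtO)2P(O)CH2CO2Et, NaH, THF, 0 °C → rt; chromatographic removal of the Z isomer
Reagents that add atoms: triethyl phosphonoacetate, CCOC(=O)CP(=O)(OCC)OCC
Why: Horner–Wadsworth–Emmons olefination of the ketone with a stabilised phosphonate should place the ester trans to the bulkier dioxolane (E), creating C1=C10.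

Step 4
Reactants: 4 ethyl (2E)-3-[(4S)-2,2-dimethyl-1,3-dioxolan-4-yl]but-2-enoate
Product: 5 (2E)-3-[(4S)-2,2-dimethyl-1,3-dioxolan-4-yl]but-2-en-1-ol
Conditions: i-Bu2AlH, CH2Cl2, −78 °C
Reagents that add atoms: none
Why: 1,2-reduction of the enoate by the aluminium hydride gives the E allylic alcohol and leaves the acetonide intact.

Step 5
Reactants: 5 (2E)-3-[(4S)-2,2-dimethyl-1,3-dioxolan-4-yl]but-2-en-1-ol; 6 3-methylbut-3-enoic acid
Product: 7 (2E)-3-[(4S)-2,2-dimethyl-1,3-dioxolan-4-yl]but-2-en-1-yl 3-methylbut-3-enoate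
Conditions: PPh3, DIAD, THF, 0 °C → rt
Reagents that add atoms: none
Why: Mitsunobu esterification of the primary allylic alcohol runs without acyl activation, so the β,γ-unsaturated acid should not move into conjugation, and SN2' attack is blocked by the fully substituted C10.

Step 6
Reactants: 7 (2E)-3-[(4S)-2,2-dimethyl-1,3-dioxolan-4-yl]but-2-en-1-yl 3-methylbut-3-enoate
Product: 10 (2S,3S)-3-[(4S)-2,2-dimethyl-1,3-dioxolan-4-yl]-3-methyl-2-(prop-1-en-2-yl)pent-4-enoic acid, via silyl ketene acetal 8 (not isolated), via trimethylsilyl ester 9 (not isolated)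
Conditions: LiN(SiMe3)2, Et3N, toluene, −78 °C; TMSCl, −78 °C → rt, then 50 °C; 1 M HCl
Reagents that add atoms: none
Why: Ireland–Claisen rearrangement: E-selective enolisation gives ketene acetal 8 (isopropenyl cis to the allyloxy oxygen), whose chair transition state with the E alkene fixes C5 against C10, while the dioxolane sets the face through a Felkin–Anh-type arrangement (C9–O anti to the forming C5–C10 bond, C8 over the alkene toward the small C1–H, C9–H toward C14), which should give 5S,10S.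

Step 7
Reactants: 10 (2S,3S)-3-[(4S)-2,2-dimethyl-1,3-dioxolan-4-yl]-3-methyl-2-(prop-1-en-2-yl)pent-4-enoic acid
Product: 11 (2S,3S)-3-[(4S)-2,2-dimethyl-1,3-dioxolan-4-yl]-N-methoxy-N,3-dimethyl-2-(prop-1-en-2-yl)pent-4-enamide
Conditions: MeNHOMe·HCl, EDC·HCl, HOBt, N-methylmorpholine, CH2Cl2, 0 °C → rt
Reagents that add atoms: N,O-dimethylhydroxylamine hydrochloride, CNOC.Cl
Why: Carbodiimide-mediated amidation through the HOBt active ester gives the Weinreb amide under conditions mild enough to keep the C5 centre.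

Step 8
Reactants: 11 (2S,3S)-3-[(4S)-2,2-dimethyl-1,3-dioxolan-4-yl]-N-methoxy-N,3-dimethyl-2-(prop-1-en-2-yl)pent-4-enamide
Product: 12 (2S,3S)-3-[(4S)-2,2-dimethyl-1,3-dioxolan-4-yl]-1-(1,3-dithian-2-yl)-3-methyl-2-(prop-1-en-2-yl)pent-4-en-1-one
Conditions: 1,3-dithiane, n-BuLi, THF, −30 °C; then 11, −78 → 0 °C; aq. NH4Cl
Reagents that add atoms: 1,3-dithiane, C1CSCSC1
Why: Corey–Seebach acylation: 2-lithio-1,3-dithiane adds to the Weinreb amide and the chelated tetrahedral intermediate collapses to the ketone only on work-up, which brings in C7 as a masked aldehyde.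

Step 9
Reactants: 12 (2S,3S)-3-[(4S)-2,2-dimethyl-1,3-dioxolan-4-yl]-1-(1,3-dithian-2-yl)-3-methyl-2-(prop-1-en-2-yl)pent-4-en-1-one
Product: 13 (1S,2S,3S)-3-[(4S)-2,2-dimethyl-1,3-dioxolan-4-yl]-1-(1,3-dithian-2-yl)-3-methyl-2-(prop-1-en-2-yl)pent-4-en-1-ol
Conditions: LiBH(s-Bu)3, THF, −78 °C; aq. NH4Cl
Reagents that add atoms: none
Why: Felkin–Anh reduction: the bulky hydride should attack the C6 ketone anti to the quaternary C10 with the isopropenyl group inside, which sets C6 as the target needs (a carbon nucleophile adding to the C6 aldehyde would give the opposite epimer).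

Step 10
Reactants: 13 (1S,2S,3S)-3-[(4S)-2,2-dimethyl-1,3-dioxolan-4-yl]-1-(1,3-dithian-2-yl)-3-methyl-2-(prop-1-en-2-yl)pent-4-en-1-ol
Product: 14 2-{(1S,2S,3S)-3-[(4S)-2,2-dimethyl-1,3-dioxolan-4-yl]-1-[(4-methoxybenzyl)oxy]-3-methyl-2-(prop-1-en-2-yl)pent-4-en-1-yl}-1,3-dithiane
Conditions: NaH, PMBCl, Bu4NI (cat.), DMF, 0 °C → rt
Reagents that add atoms: 4-methoxybenzyl chloride, COc1ccc(CCl)cc1
Why: Williamson etherification protects C6–OH as an ether that is a poor leaving group in the chromium step and can later be removed oxidatively, independently of the C9 silyl ether.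

Step 11
Reactants: 14 2-{(1S,2S,3S)-3-[(4S)-2,2-dimethyl-1,3-dioxolan-4-yl]-1-[(4-methoxybenzyl)oxy]-3-methyl-2-(prop-1-en-2-yl)pent-4-en-1-yl}-1,3-dithiane
Product: 15 (2S,3S,4S,5S)-5-(1,3-dithian-2-yl)-3-ethenyl-5-[(4-methoxybenzyl)oxy]-3-methyl-4-(prop-1-en-2-yl)pentane-1,2-diol
Conditions: AcOH/H2O (4:1), 40 °C
Reagents that add atoms: none
Why: Acid-catalysed hydrolysis of the terminal acetonide; the PMB ether, the dithiane and the alkenes are stable to aqueous acetic acid.

Step 12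
Reactants: 15 (2S,3S,4S,5S)-5-(1,3-dithian-2-yl)-3-ethenyl-5-[(4-methoxybenzyl)oxy]-3-methyl-4-(prop-1-en-2-yl)pentane-1,2-diol
Product: 16 bis(tert-butyldimethylsilyl) ether of 15 (C8 and C9 oxygens)
Conditions: TBSOTf, 2,6-lutidine, CH2Cl2, −78 → 0 °C
Reagents that add atoms: tert-butyldimethylsilyl triflate, CC(C)(C)[Si](C)(C)OS(=O)(=O)C(F)(F)F
Why: Silylation with the silyl triflate is reactive enough to protect both the primary C8 and the hindered C9 hydroxyl.

Step 13
Reactants: 16 bis(tert-butyldimethylsilyl) ether of 15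
Product: 17 (2S,3S,4S,5S)-5,6-bis[(tert-butyldimethylsilyl)oxy]-4-ethenyl-2-[(4-methoxybenzyl)oxy]-4-methyl-3-(prop-1-en-2-yl)hexanal
Conditions: MeI, CaCO3, MeCN/H2O (9:1), 45 °C
Reagents that add atoms: water, O
Why: Alkylative dithiane hydrolysis (S-methylation, then hydrolysis) under buffered conditions releases the C7 aldehyde without touching the silyl or PMB ethers and without epimerising C6.

Step 14
Reactants: 17 (2S,3S,4S,5S)-5,6-bis[(tert-butyldimethylsilyl)oxy]-4-ethenyl-2-[(4-methoxybenzyl)oxy]-4-methyl-3-(prop-1-en-2-yl)hexanal; 18 methyl acrylate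
Product: 19 methyl (4S,5S,6S,7S)-7,8-bis[(tert-butyldimethylsilyl)oxy]-6-ethenyl-3-hydroxy-4-[(4-methoxybenzyl)oxy]-6-methyl-2-methylidene-5-(prop-1-en-2-yl)octanoate (both C3 epimers)
Conditions: methyl acrylate (excess), DABCO (1 equiv), MeOH, rt, several days
Reagents that add atoms: none
Why: Morita–Baylis–Hillman reaction: the DABCO–acrylate zwitterion adds to the α-alkoxy-activated aldehyde and attaches C11–C13; the C7 carbinol configuration is irrelevant because C7 becomes sp2.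

Step 15
Reactants: 19 methyl (4S,5S,6S,7S)-7,8-bis[(tert-butyldimethylsilyl)oxy]-6-ethenyl-3-hydroxy-4-[(4-methoxybenzyl)oxy]-6-methyl-2-methylidene-5-(prop-1-en-2-yl)octanoate
Product: 20 methyl (2Z,4R,5S,6S,7S)-2-(bromomethyl)-7,8-bis[(tert-butyldimethylsilyl)oxy]-6-ethenyl-4-[(4-methoxybenzyl)oxy]-6-methyl-5-(prop-1-en-2-yl)oct-2-enoate
Conditions: NBS, Me2S, CH2Cl2, −20 → 20 °C
Reagents that add atoms: N-bromosuccinimide, O=C1CCC(=O)N1Br
Why: Corey–Kim-type bromination: bromide displaces the alkoxysulfonium salt of the Baylis–Hillman alcohol in SN2' fashion, moving the alkene to C7=C11 (mainly Z) and placing bromine on C13.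

Step 16
Reactants: 20 methyl (2Z,4R,5S,6S,7S)-2-(bromomethyl)-7,8-bis[(tert-butyldimethylsilyl)oxy]-6-ethenyl-4-[(4-methoxybenzyl)oxy]-6-methyl-5-(prop-1-en-2-yl)oct-2-enoate
Product: 21 methyl (2Z,4R,5S,6S,7S)-2-(bromomethyl)-7-[(tert-butyldimethylsilyl)oxy]-6-ethenyl-8-hydroxy-4-[(4-methoxybenzyl)oxy]-6-methyl-5-(prop-1-en-2-yl)oct-2-enoate
Conditions: HF·pyridine, THF, 0 °C
Reagents that add atoms: none
Why: Selective acidic fluoride cleavage of the primary silyl ether; the hindered secondary C9 ether should survive, and the pyridine is protonated so it does not attack the allylic bromide.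

Step 17
Reactants: 21 methyl (2Z,4R,5S,6S,7S)-2-(bromomethyl)-7-[(tert-butyldimethylsilyl)oxy]-6-ethenyl-8-hydroxy-4-[(4-methoxybenzyl)oxy]-6-methyl-5-(prop-1-en-2-yl)oct-2-enoate
Product: 22 methyl (2Z,4R,5S,6S,7S)-2-(bromomethyl)-7-[(tert-butyldimethylsilyl)oxy]-6-ethenyl-4-[(4-methoxybenzyl)oxy]-6-methyl-8-oxo-5-(prop-1-en-2-yl)oct-2-enoate
Conditions: Dess–Martin periodinane, NaHCO3, CH2Cl2, 0 °C → rt
Reagents that add atoms: none
Why: Dess–Martin oxidation of the primary alcohol under buffered conditions gives the C8 aldehyde in the presence of the allylic bromide.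

Step 18
Reactants: 22 methyl (2Z,4R,5S,6S,7S)-2-(bromomethyl)-7-[(tert-butyldimethylsilyl)oxy]-6-ethenyl-4-[(4-methoxybenzyl)oxy]-6-methyl-8-oxo-5-(prop-1-en-2-yl)oct-2-enoate
Product: 25 (3aR,4S,5S,6S,7S,7aR)-7-[(tert-butyldimethylsilyl)oxy]-6-ethenyl-4-[(4-methoxybenzyl)oxy]-6-methyl-3-methylidene-5-(prop-1-en-2-yl)hexahydro-1-benzofuran-2(3H)-one, via allylchromium species 23 (not isolated), via chromium alkoxide 24 (not isolated)
Conditions: CrCl2 (4 equiv), THF, 0.01 M, rt; aq. NH4Cl; PPTS (cat.), CH2Cl2 if lactonisation is incomplete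
Reagents that add atoms: none
Why: Two equivalents of CrCl2 (divalent chromium) reduce the C13–Br bond by successive one-electron transfers to the allylchromium species 23 (trivalent chromium), whose C13- and C7-bound σ forms interconvert, so both enoate isomers of 22 give the same nucleophile; it adds through its γ carbon C7 to the C8 aldehyde in a closed six-membered chromium-bridged transition state with allylic transposition, an intramolecular Nozaki–Hiyama allylation whose closest precedent is the CrCl2- or zinc-mediated cyclisation of 2-(bromomethyl)enoate aldehydes to fused α-methylene lactones. The cyclohexane closes 6-exo-trig at C7–C8, and the C8 chromium alkoxide 24 then closes the lactone 5-exo-trig by acyl substitution at the C12 ester with loss of methoxide. C7 and C8 are set together: the allylchromium reacts in the geometry with C6 cis to C13 (ester trans to the chain), which in the chair-chair array puts the C11 arm equatorial and the aldehyde oxygen axial on the forming ring, that is syn addition and a cis ring fusion. The existing centres choose the face pair: the chair that keeps C6–OPMB, C9–OTBS and C14 equatorial (isopropenyl and vinyl axial) leads to 7R,8R, whereas the other chair would stack C6–O, C8–O and C14 syn-axially. The step needs C7–C11 trans to the C6 oxygen and cis to the C8 oxygen; the C6 ether is too poor a leaving group for elimination from the allylchromium, and high dilution suppresses intermolecular allylation.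

Step 19
Reactants: 25 (3aR,4S,5S,6S,7S,7aR)-7-[(tert-butyldimethylsilyl)oxy]-6-ethenyl-4-[(4-methoxybenzyl)oxy]-6-methyl-3-methylidene-5-(prop-1-en-2-yl)hexahydro-1-benzofuran-2(3H)-one
Product: 26 (3aR,4S,5S,6S,7S,7aR)-7-[(tert-butyldimethylsilyl)oxy]-6-ethenyl-4-hydroxy-6-methyl-3-methylidene-5-(prop-1-en-2-yl)hexahydro-1-benzofuran-2(3H)-one
Conditions: DDQ, CH2Cl2/pH 7 buffer, 0 °C → rt
Reagents that add atoms: none
Why: Oxidative PMB cleavage by DDQ (hydride abstraction, then hydrolysis of the oxocarbenium ion) frees C6–OH; the silyl ether, the lactone and the alkenes are inert.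

Step 20
Reactants: 26 (3aR,4S,5S,6S,7S,7aR)-7-[(tert-butyldimethylsilyl)oxy]-6-ethenyl-4-hydroxy-6-methyl-3-methylidene-5-(prop-1-en-2-yl)hexahydro-1-benzofuran-2(3H)-one; 27 angelic acid
Product: 29 (3aR,4S,5S,6S,7S,7aR)-7-[(tert-butyldimethylsilyl)oxy]-6-ethenyl-6-methyl-3-methylidene-2-oxo-5-(prop-1-en-2-yl)octahydro-1-benzofuran-4-yl (2Z)-2-methylbut-2-enoate, via mixed anhydride 28 (not isolated)
Conditions: 27, 2,4,6-trichlorobenzoyl chloride, Et3N, toluene, rt; then 26, toluene, 80 °C (no DMAP)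
Reagents that add atoms: none
Why: Yamaguchi esterification: the alcohol attacks the less hindered angeloyl carbonyl of mixed anhydride 28 under DMAP-free conditions that should keep the Z geometry, and acylating before C3 is oxidised avoids a lactol between C6–OH and the C3 aldehyde.

Step 21
Reactants: 29 (3aR,4S,5S,6S,7S,7aR)-7-[(tert-butyldimethylsilyl)oxy]-6-ethenyl-6-methyl-3-methylidene-2-oxo-5-(prop-1-en-2-yl)octahydro-1-benzofuran-4-yl (2Z)-2-methylbut-2-enoate
Product: 31 (3aR,4S,5R,6S,7S,7aR)-7-[(tert-butyldimethylsilyl)oxy]-6-ethenyl-6-methyl-3-methylidene-2-oxo-5-(3-oxoprop-1-en-2-yl)octahydro-1-benzofuran-4-yl (2Z)-2-methylbut-2-enoate, via allylic alcohol 30 (not isolated)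
Conditions: SeO2 (0.5 equiv), t-BuOOH, CH2Cl2, rt; then MnO2, CH2Cl2, rt
Reagents that add atoms: selenium dioxide, O=[Se]=O (transfers the oxygen); tert-butyl hydroperoxide, CC(C)(C)OO (reoxidant and ultimate oxygen source)
Why: Selenium dioxide allylic oxidation (ene reaction, then [2,3] shift) should attack the isopropenyl group, the only electron-rich alkene with allylic hydrogens, at its methyl group rather than the C5 methine, and MnO2 then takes allylic alcohol 30 to the enal; the electron-poor angelate and methylene lactone react far more slowly.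

Step 22
Reactants: 31 (3aR,4S,5R,6S,7S,7aR)-7-[(tert-butyldimethylsilyl)oxy]-6-ethenyl-6-methyl-3-methylidene-2-oxo-5-(3-oxoprop-1-en-2-yl)octahydro-1-benzofuran-4-yl (2Z)-2-methylbut-2-enoate
Product: 32 (3aR,4S,5R,6S,7S,7aR)-6-ethenyl-7-hydroxy-6-methyl-3-methylidene-2-oxo-5-(3-oxoprop-1-en-2-yl)octahydro-1-benzofuran-4-yl (2Z)-2-methylbut-2-enoate
Conditions: HF·pyridine, THF, rt
Reagents that add atoms: none
Why: Fluoride-mediated desilylation under acidic conditions frees C9–OH and should be tolerated by the enal, the angelate and the methylene lactone; C9–O and the C5 side chain are trans, so no lactol can form.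

Step 23
Reactants: 32 (3aR,4S,5R,6S,7S,7aR)-6-ethenyl-7-hydroxy-6-methyl-3-methylidene-2-oxo-5-(3-oxoprop-1-en-2-yl)octahydro-1-benzofuran-4-yl (2Z)-2-methylbut-2-enoate
Product: 33 (3aR,4S,5R,6S,7S,7aR)-7-hydroxy-6-methyl-3-methylidene-6-[(2S)-oxiran-2-yl]-2-oxo-5-(3-oxoprop-1-en-2-yl)octahydro-1-benzofuran-4-yl (2Z)-2-methylbut-2-enoate (CNP0113462.5)
Conditions: VO(acac)2 (cat.), t-BuOOH, CH2Cl2, 0 °C → rt
Reagents that add atoms: tert-butyl hydroperoxide, CC(C)(C)OO
Why: Vanadium-catalysed hydroxyl-directed epoxidation of the homoallylic alcohol: the vanadate ester (pentavalent vanadium) of the equatorial C9–OH delivers the peroxide oxygen to the axial vinyl group on the face turned toward C9, in the rotamer that keeps C2 over C14 and away from the syn-axial lactone oxygen, which should give 1S; the other three alkenes are electron-poor and have no directing hydroxyl.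

**Compound list**

1 | (R)-2,3-O-isopropylideneglyceraldehyde [(4R)-2,2-dimethyl-1,3-dioxolane-4-carbaldehyde] | O=C[C@H]1COC(C)(C)O1 | starting material
2 | 1-[(4R)-2,2-dimethyl-1,3-dioxolan-4-yl]ethan-1-ol (both carbinol epimers) | CC(O)[C@H]1COC(C)(C)O1 | intermediate
3 | 1-[(4R)-2,2-dimethyl-1,3-dioxolan-4-yl]ethan-1-one | CC(=O)[C@H]1COC(C)(C)O1 | intermediate
4 | ethyl (2E)-3-[(4S)-2,2-dimethyl-1,3-dioxolan-4-yl]but-2-enoate | CCOC(=O)/C=C(\C)[C@H]1COC(C)(C)O1 | intermediate
5 | (2E)-3-[(4S)-2,2-dimethyl-1,3-dioxolan-4-yl]but-2-en-1-ol | OC/C=C(\C)[C@H]1COC(C)(C)O1 | intermediate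
6 | 3-methylbut-3-enoic acid | C=C(C)CC(=O)O | starting material
7 | (2E)-3-[(4S)-2,2-dimethyl-1,3-dioxolan-4-yl]but-2-en-1-yl 3-methylbut-3-enoate | C=C(C)CC(=O)OC/C=C(\C)[C@H]1COC(C)(C)O1 | intermediate
8 | E trimethylsilyl ketene acetal of 7 (isopropenyl cis to the allyloxy oxygen; not isolated) | C=C(C)/C=C(/O[Si](C)(C)C)OC/C=C(\C)[C@H]1COC(C)(C)O1 | intermediate
9 | trimethylsilyl ester of acid 10 (not isolated) | C1OC(C)(C)O[C@H]1[C@@](C)(C=C)[C@H](C(C)=C)C(=O)O[Si](C)(C)C | intermediate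
10 | (2S,3S)-3-[(4S)-2,2-dimethyl-1,3-dioxolan-4-yl]-3-methyl-2-(prop-1-en-2-yl)pent-4-enoic acid | C1OC(C)(C)O[C@H]1[C@@](C)(C=C)[C@H](C(C)=C)C(=O)O | intermediate
11 | (2S,3S)-3-[(4S)-2,2-dimethyl-1,3-dioxolan-4-yl]-N-methoxy-N,3-dimethyl-2-(prop-1-en-2-yl)pent-4-enamide | C1OC(C)(C)O[C@H]1[C@@](C)(C=C)[C@H](C(C)=C)C(=O)N(C)OC | intermediate
12 | (2S,3S)-3-[(4S)-2,2-dimethyl-1,3-dioxolan-4-yl]-1-(1,3-dithian-2-yl)-3-methyl-2-(prop-1-en-2-yl)pent-4-en-1-one | C1OC(C)(C)O[C@H]1[C@@](C)(C=C)[C@H](C(C)=C)C(=O)C1SCCCS1 | intermediate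
13 | (1S,2S,3S)-3-[(4S)-2,2-dimethyl-1,3-dioxolan-4-yl]-1-(1,3-dithian-2-yl)-3-methyl-2-(prop-1-en-2-yl)pent-4-en-1-ol | C1OC(C)(C)O[C@H]1[C@@](C)(C=C)[C@H](C(C)=C)[C@H](O)C1SCCCS1 | intermediate
14 | 2-{(1S,2S,3S)-3-[(4S)-2,2-dimethyl-1,3-dioxolan-4-yl]-1-[(4-methoxybenzyl)oxy]-3-methyl-2-(prop-1-en-2-yl)pent-4-en-1-yl}-1,3-dithiane | C1OC(C)(C)O[C@H]1[C@@](C)(C=C)[C@H](C(C)=C)[C@H](OCc1ccc(OC)cc1)C1SCCCS1 | intermediate
15 | (2S,3S,4S,5S)-5-(1,3-dithian-2-yl)-3-ethenyl-5-[(4-methoxybenzyl)oxy]-3-methyl-4-(prop-1-en-2-yl)pentane-1,2-diol | OC[C@@H](O)[C@@](C)(C=C)[C@H](C(C)=C)[C@H](OCc1ccc(OC)cc1)C1SCCCS1 | intermediate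
16 | bis(tert-butyldimethylsilyl) ether of 15 (C8 and C9 oxygens) | CC(C)(C)[Si](C)(C)OC[C@@H](O[Si](C)(C)C(C)(C)C)[C@@](C)(C=C)[C@H](C(C)=C)[C@H](OCc1ccc(OC)cc1)C1SCCCS1 | intermediate
17 | (2S,3S,4S,5S)-5,6-bis[(tert-butyldimethylsilyl)oxy]-4-ethenyl-2-[(4-methoxybenzyl)oxy]-4-methyl-3-(prop-1-en-2-yl)hexanal | CC(C)(C)[Si](C)(C)OC[C@@H](O[Si](C)(C)C(C)(C)C)[C@@](C)(C=C)[C@H](C(C)=C)[C@H](OCc1ccc(OC)cc1)C=O | intermediate
18 | methyl acrylate | C=CC(=O)OC | starting material
19 | methyl (4S,5S,6S,7S)-7,8-bis[(tert-butyldimethylsilyl)oxy]-6-ethenyl-3-hydroxy-4-[(4-methoxybenzyl)oxy]-6-methyl-2-methylidene-5-(prop-1-en-2-yl)octanoate (both C3 epimers) | CC(C)(C)[Si](C)(C)OC[C@@H](O[Si](C)(C)C(C)(C)C)[C@@](C)(C=C)[C@H](C(C)=C)[C@H](OCc1ccc(OC)cc1)C(O)C(=C)C(=O)OC | intermediate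
20 | methyl (2Z,4R,5S,6S,7S)-2-(bromomethyl)-7,8-bis[(tert-butyldimethylsilyl)oxy]-6-ethenyl-4-[(4-methoxybenzyl)oxy]-6-methyl-5-(prop-1-en-2-yl)oct-2-enoate | CC(C)(C)[Si](C)(C)OC[C@@H](O[Si](C)(C)C(C)(C)C)[C@@](C)(C=C)[C@H](C(C)=C)[C@H](OCc1ccc(OC)cc1)/C=C(\CBr)C(=O)OC | intermediate
21 | methyl (2Z,4R,5S,6S,7S)-2-(bromomethyl)-7-[(tert-butyldimethylsilyl)oxy]-6-ethenyl-8-hydroxy-4-[(4-methoxybenzyl)oxy]-6-methyl-5-(prop-1-en-2-yl)oct-2-enoate | OC[C@@H](O[Si](C)(C)C(C)(C)C)[C@@](C)(C=C)[C@H](C(C)=C)[C@H](OCc1ccc(OC)cc1)/C=C(\CBr)C(=O)OC | intermediate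
22 | methyl (2Z,4R,5S,6S,7S)-2-(bromomethyl)-7-[(tert-butyldimethylsilyl)oxy]-6-ethenyl-4-[(4-methoxybenzyl)oxy]-6-methyl-8-oxo-5-(prop-1-en-2-yl)oct-2-enoate | O=C[C@@H](O[Si](C)(C)C(C)(C)C)[C@@](C)(C=C)[C@H](C(C)=C)[C@H](OCc1ccc(OC)cc1)/C=C(\CBr)C(=O)OC | intermediate
23 | allylchromium dichloride from 22 (trivalent chromium, drawn with chromium on C13; not isolated) | O=C[C@@H](O[Si](C)(C)C(C)(C)C)[C@@](C)(C=C)[C@H](C(C)=C)[C@H](OCc1ccc(OC)cc1)/C=C(\C[Cr](Cl)Cl)C(=O)OC | intermediate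
24 | C8 chromium alkoxide of the cis hydroxy ester, drawn as the free alcohol (not isolated) | O[C@@H]1[C@H](C(=C)C(=O)OC)[C@@H](OCc2ccc(OC)cc2)[C@@H](C(C)=C)[C@](C)(C=C)[C@@H]1O[Si](C)(C)C(C)(C)C | intermediate
25 | (3aR,4S,5S,6S,7S,7aR)-7-[(tert-butyldimethylsilyl)oxy]-6-ethenyl-4-[(4-methoxybenzyl)oxy]-6-methyl-3-methylidene-5-(prop-1-en-2-yl)hexahydro-1-benzofuran-2(3H)-one | C=C1C(=O)O[C@@H]2[C@H]1[C@@H](OCc1ccc(OC)cc1)[C@@H](C(C)=C)[C@](C)(C=C)[C@@H]2O[Si](C)(C)C(C)(C)C | intermediate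
26 | (3aR,4S,5S,6S,7S,7aR)-7-[(tert-butyldimethylsilyl)oxy]-6-ethenyl-4-hydroxy-6-methyl-3-methylidene-5-(prop-1-en-2-yl)hexahydro-1-benzofuran-2(3H)-one | C=C1C(=O)O[C@@H]2[C@H]1[C@@H](O)[C@@H](C(C)=C)[C@](C)(C=C)[C@@H]2O[Si](C)(C)C(C)(C)C | intermediate
27 | angelic acid [(2Z)-2-methylbut-2-enoic acid] | C/C=C(/C)C(=O)O | starting material
28 | angelic 2,4,6-trichlorobenzoic anhydride (not isolated) | C/C=C(/C)C(=O)OC(=O)c1c(Cl)cc(Cl)cc1Cl | intermediate
29 | (3aR,4S,5S,6S,7S,7aR)-7-[(tert-butyldimethylsilyl)oxy]-6-ethenyl-6-methyl-3-methylidene-2-oxo-5-(prop-1-en-2-yl)octahydro-1-benzofuran-4-yl (2Z)-2-methylbut-2-enoate | C=C1C(=O)O[C@@H]2[C@H]1[C@@H](OC(=O)/C(C)=C\C)[C@@H](C(C)=C)[C@](C)(C=C)[C@@H]2O[Si](C)(C)C(C)(C)C | intermediate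
30 | (3aR,4S,5S,6S,7S,7aR)-7-[(tert-butyldimethylsilyl)oxy]-6-ethenyl-5-(3-hydroxyprop-1-en-2-yl)-6-methyl-3-methylidene-2-oxooctahydro-1-benzofuran-4-yl (2Z)-2-methylbut-2-enoate (not isolated) | C=C1C(=O)O[C@@H]2[C@H]1[C@@H](OC(=O)/C(C)=C\C)[C@@H](C(=C)CO)[C@](C)(C=C)[C@@H]2O[Si](C)(C)C(C)(C)C | intermediate
31 | (3aR,4S,5R,6S,7S,7aR)-7-[(tert-butyldimethylsilyl)oxy]-6-ethenyl-6-methyl-3-methylidene-2-oxo-5-(3-oxoprop-1-en-2-yl)octahydro-1-benzofuran-4-yl (2Z)-2-methylbut-2-enoate | C=C1C(=O)O[C@@H]2[C@H]1[C@@H](OC(=O)/C(C)=C\C)[C@@H](C(=C)C=O)[C@](C)(C=C)[C@@H]2O[Si](C)(C)C(C)(C)C | intermediate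
32 | (3aR,4S,5R,6S,7S,7aR)-6-ethenyl-7-hydroxy-6-methyl-3-methylidene-2-oxo-5-(3-oxoprop-1-en-2-yl)octahydro-1-benzofuran-4-yl (2Z)-2-methylbut-2-enoate | C=C1C(=O)O[C@@H]2[C@H]1[C@@H](OC(=O)/C(C)=C\C)[C@@H](C(=C)C=O)[C@](C)(C=C)[C@@H]2O | intermediate
33 | (3aR,4S,5R,6S,7S,7aR)-7-hydroxy-6-methyl-3-methylidene-6-[(2S)-oxiran-2-yl]-2-oxo-5-(3-oxoprop-1-en-2-yl)octahydro-1-benzofuran-4-yl (2Z)-2-methylbut-2-enoate | C=C1C(=O)O[C@@H]2[C@H]1[C@@H](OC(=O)/C(C)=C\C)[C@@H](C(=C)C=O)[C@](C)([C@H]1CO1)[C@@H]2O | target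

**Totals**

Total step count: 23. Longest linear sequence: 23 steps (1 → 33); compounds 6, 18 and 27 enter directly.

**Three steps most likely to fail**

Step 6. The dioxolane may discriminate poorly between the two faces of the trisubstituted alkene, or the enolate may form as a geometric mixture, which would scramble C5 against C10. The fallback moves control from the substrate to a reagent. It sets out from ester 7, which is treated with (4R,5R)-2-bromo-4,5-diphenyl-1,3-bis(4-methylphenylsulfonyl)-1,3,2-diazaborolidine and Et3N in toluene at −78 °C to give the boron ketene acetal F1. On warming to −20 °C the chiral diazaborolidine, not the dioxolane, should decide the face of the chair transition state; the antipodal controller is used if it proves to be the matched one. Hydrolytic work-up gives acid 10, where the route is rejoined.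

Step 18. The ring may close through the other allylchromium geometry or the other chair, giving the trans-fused or the doubly epimeric cis lactone, or the bromide may be reduced without carbon–carbon bond formation. The fallback replaces the closed metal-bridged transition state by a Lewis-acid-promoted allylstannane addition. It sets out from alcohol 21, which with (Bu3Sn)2 and Pd2(dba)3 (zerovalent palladium) in THF gives the allylstannane alcohol F2. Dess–Martin oxidation gives the stannyl aldehyde F3, and BF3·OEt2 in CH2Cl2 at −78 °C closes the ring through an open synclinal transition state on the same chair. The resulting hydroxy ester 24 lactonises to 25, where the route is rejoined.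

Step 23. Oxygen transfer to the monosubstituted alkene may be slow, and delivery may occur to the wrong face of the vinyl group. The fallback gives up direction and resolves afterwards. It sets out from 32, which is epoxidised with mCPBA (NaHCO3 buffer, CH2Cl2) to give 33 together with its C1 epimer F4. Hydrolytic kinetic resolution follows, with water and Jacobsen's (salen)Co(OAc) complex (trivalent cobalt; salen = N,N'-bis(3,5-di-tert-butylsalicylidene)cyclohexane-1,2-diamine dianion; the enantiomer that consumes the 1R epoxide). This should open only F4 to the triol F5 and leave 33, where the route ends.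

**Further compounds**

F1 | step 6 | boron ketene acetal of 7 with the (4R,5R)-4,5-diphenyl-1,3-bis(4-methylphenylsulfonyl)-1,3,2-diazaborolidin-2-yl group on oxygen | C=C(C)/C=C(/OB1N(S(=O)(=O)c2ccc(C)cc2)[C@H](c2ccccc2)[C@@H](c2ccccc2)N1S(=O)(=O)c1ccc(C)cc1)OC/C=C(\C)[C@H]1COC(C)(C)O1
F2 | step 18 | methyl (2Z,4R,5S,6S,7S)-7-[(tert-butyldimethylsilyl)oxy]-6-ethenyl-8-hydroxy-4-[(4-methoxybenzyl)oxy]-6-methyl-5-(prop-1-en-2-yl)-2-[(tributylstannyl)methyl]oct-2-enoate | OC[C@@H](O[Si](C)(C)C(C)(C)C)[C@@](C)(C=C)[C@H](C(C)=C)[C@H](OCc1ccc(OC)cc1)/C=C(\C[Sn](CCCC)(CCCC)CCCC)C(=O)OC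
F3 | step 18 | methyl (2Z,4R,5S,6S,7S)-7-[(tert-butyldimethylsilyl)oxy]-6-ethenyl-4-[(4-methoxybenzyl)oxy]-6-methyl-8-oxo-5-(prop-1-en-2-yl)-2-[(tributylstannyl)methyl]oct-2-enoate | O=C[C@@H](O[Si](C)(C)C(C)(C)C)[C@@](C)(C=C)[C@H](C(C)=C)[C@H](OCc1ccc(OC)cc1)/C=C(\C[Sn](CCCC)(CCCC)CCCC)C(=O)OC
F4 | step 23 | C1 epimer of 33, with a (2R)-oxiran-2-yl group | C=C1C(=O)O[C@@H]2[C@H]1[C@@H](OC(=O)/C(C)=C\C)[C@@H](C(=C)C=O)[C@](C)([C@@H]1CO1)[C@@H]2O
F5 | step 23 | triol formed from F4 by opening of the epoxide at C2 (1,2-dihydroxyethyl group on C10) | C=C1C(=O)O[C@@H]2[C@H]1[C@@H](OC(=O)/C(C)=C\C)[C@@H](C(=C)C=O)[C@](C)([C@@H](O)CO)[C@@H]2O
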